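**Plan**

- Retrosynthesis: the thirteen benzyl ethers come off last. Ring C of the upper (epigallocatechin gallate) unit is then cut at C4–C4a and C2–C3 in one stroke, giving an O-aryl oxocarbenium ion (ring A, O1, C2 with ring B) and an (E)-enol gallate (C3=C4) that already carries the catechin unit on C4.
- Enabling feature: in ring C the aryl ether oxygen O1 links ring A carbon C8a to the benzylic C2, so C4a=C8a–O1=C2 can act as a cationic 2-oxadiene. C3 bears the acyloxy group and C4 the 2,4,6-trioxygenated ring A of catechin (through its C8), which stabilises a cation at C4 only and so fixes the regiochemistry.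
- Forward order: (+)-catechin → penta-O-benzyl ether → 8-bromide → (E)-alkenylboronate → trifluoroborate → (E)-enol gallate. Separately, tribenzylgallaldehyde → dimethyl acetal → O-aryl O-methyl acetal. The polar [4+2] step then builds ring C and joins rings A and B, the gallate and the catechin unit; hydrogenolysis ends the route.
- Stereochemistry: the lower unit (2R,3S) comes from (+)-catechin. In the key step C2 is set by a chiral phosphoramidate counter-anion, C3 by endo placement of the galloyloxy group (2,3-cis) and C4 by the E geometry of the enol ester (3,4-trans).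

Key step: step 9

Remark on the target: it is read as epigallocatechin 3-O-gallate-(4β→8)-catechin, upper unit 2R,3R,4R (2,3-cis, 3,4-trans), lower unit 2R,3S.

Remark on the acid catalyst: the enantiomer that delivers the 2R,3R,4R adduct is fixed in a first screen, and the route is written for it.

**Route**

Step 1
Reactants: 1 (+)-catechin
Product: 2 5,7,3',4'-tetra-O-benzyl-(+)-catechin
Conditions: BnBr (4.4 equiv), K2CO3, DMF, 0 °C to rt
Reagents that add atoms: benzyl bromide, BrCc1ccccc1
Why: Williamson etherification with carbonate deprotonates only the four phenols, so the secondary alcohol stays free and no stereocentre is touched.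

Step 2
Reactants: 2 5,7,3',4'-tetra-O-benzyl-(+)-catechin
Product: 3 3,5,7,3',4'-penta-O-benzyl-(+)-catechin
Conditions: NaH, BnBr, Bu4NI (cat.), DMF, 0 °C to rt
Reagents that add atoms: benzyl bromide, BrCc1ccccc1
Why: Williamson etherification of the C3 alkoxide should proceed cleanly once the phenols are capped, because the base-induced C2 epimerisation of catechins needs a free B-ring phenol.

Step 3
Reactants: 3 3,5,7,3',4'-penta-O-benzyl-(+)-catechin
Product: 4 8-bromo-3,5,7,3',4'-penta-O-benzyl-(+)-catechin
Conditions: NBS (1.0 equiv), CH2Cl2, −78 °C to rt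
Reagents that add atoms: N-bromosuccinimide, O=C1CCC(=O)N1Br
Why: electrophilic aromatic bromination of benzylated flavan-3-ols is expected at C8, the most nucleophilic position of the 5,7-dialkoxy ring A, ahead of C6 and of ring B.

Step 4
Reactants: 4 8-bromo-3,5,7,3',4'-penta-O-benzyl-(+)-catechin; 5 (E)-1,2-bis(4,4,5,5-tetramethyl-1,3,2-dioxaborolan-2-yl)ethene (3 equiv)
Product: 6 (E)-2-(penta-O-benzylcatechin-8-yl)ethenylboronic acid pinacol ester
Conditions: Pd(OAc)2 (5 mol %), SPhos (10 mol %), K3PO4, 1,4-dioxane/H2O, 80 °C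
Reagents that add atoms: none
Why: Suzuki–Miyaura mono-coupling with an excess of the diborylethene should transfer one boryl-vinyl unit with retention of the E geometry, the hindered product boronate being slower to couple a second time than the unhindered reagent.

Step 5
Reactants: 6 (E)-2-(penta-O-benzylcatechin-8-yl)ethenylboronic acid pinacol ester
Product: 7 potassium (E)-[2-(penta-O-benzylcatechin-8-yl)ethenyl]trifluoroborate
Conditions: KHF2 (aq.), MeOH/THF, rt
Reagents that add atoms: potassium hydrogen difluoride, F.[F-].[K+]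
Why: exchange of the pinacol ester for fluoride with KHF2 is the standard route to alkenyltrifluoroborates and leaves the alkene geometry untouched.

Step 6
Reactants: 7 potassium (E)-[2-(penta-O-benzylcatechin-8-yl)ethenyl]trifluoroborate; 8 3,4,5-tris(benzyloxy)benzoic acid
Product: 9 (E)-2-(penta-O-benzylcatechin-8-yl)ethenyl 3,4,5-tris(benzyloxy)benzoate
Conditions: Cu(OAc)2 (20 mol %), DMAP, 4 Å MS, O2 (1 atm), CH2Cl2, 40 °C
Reagents that add atoms: none
Why: copper-catalysed oxidative C–O coupling of an alkenyltrifluoroborate with a carboxylic acid (Chan–Lam type, non-decarboxylative) should give the enol ester by transmetalation and reductive elimination with retention of the E geometry.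

Step 7
Reactants: 10 3,4,5-tris(benzyloxy)benzaldehyde
Product: 11 3,4,5-tris(benzyloxy)benzaldehyde dimethyl acetal
Conditions: HC(OMe)3, TsOH·H2O (cat.), MeOH, rt; Et3N quench
Reagents that add atoms: trimethyl orthoformate, COC(OC)OC; methanol, CO
Why: acid-catalysed acetalisation driven by the orthoformate as water scavenger is routine for electron-rich benzaldehydes and does not affect benzyl ethers.

Step 8
Reactants: 11 3,4,5-tris(benzyloxy)benzaldehyde dimethyl acetal; 12 3,5-bis(benzyloxy)phenol
Product: 14 racemic [3,5-bis(benzyloxy)phenoxy](methoxy)[3,4,5-tris(benzyloxy)phenyl]methane (O-aryl O-methyl acetal), via α-chloro ether 13 (not isolated)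
Conditions: AcCl (1.05 equiv), Zn(OAc)2 (1 mol %), toluene, rt; then added to 12, NaH, THF, 0 °C; Et3N-buffered silica
Reagents that add atoms: none
Why: acyl chloride cleavage of a dimethyl acetal gives the α-chloro ether, which should O-alkylate the sodium phenoxide in the way chloromethyl ethers do (Williamson-type, as in MOM ether formation); the acetal stereocentre is racemic and is erased in step 9.

Step 9
Reactants: 9 (E)-2-(penta-O-benzylcatechin-8-yl)ethenyl 3,4,5-tris(benzyloxy)benzoate; 14 racemic O-aryl O-methyl acetal (1.5 equiv)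
Product: 16 tridecabenzyl ether of the target (upper unit 2R,3R,4R; lower unit 2R,3S), via oxocarbenium ion 15 (not isolated)
Conditions: 3,3'-bis(2,4,6-triisopropylphenyl)-1,1'-binaphthyl-2,2'-diyl N-triflylphosphoramide, (ArO)2P(O)NHSO2CF3 (10 mol %, the enantiomer that gives the 2R,3R,4R upper unit), 5 Å MS, toluene/CH2Cl2, −40 °C
Reagents that add atoms: none
Why: Proposed new method: the chiral acid protonates the more basic methoxy oxygen of 14 and expels methanol to give the E-configured O-aryl oxocarbenium ion 15, a cationic 2-oxadiene (C4a=C8a–O1=C2) held as an ion pair with the chiral phosphoramidate; the enol ester 9 bonds through its acyloxy-bearing carbon (C3) to C2, the charge passes to C4 as a para-quinone-methide-type cation of the trioxygenated catechin ring, the ortho carbon C4a of ring A captures it, and rearomatisation returns the proton to the catalyst. The closest known reaction type is the Lewis-acid-promoted oxa-Povarov reaction of O-aryl mixed acetals with styrenes, together with chiral-Brønsted-acid-controlled Povarov and oxocarbenium cycloadditions; new are an enol ester of a 2-arylethenol as the two-carbon partner and anion control of the facial sense. Ring C closes as an asynchronous polar [4+2] cycloaddition of inverse electron demand, which in its stepwise limit is a Prins-type C2–C3 bond formation followed by a 6-exo-trig Friedel–Crafts closure of C4a onto the C4 cation. C2 is set by the chiral anion, which shields one face of the oxocarbenium carbon; C3 is set relative to C2 by endo placement of the galloyloxy group under the cationic O1=C2 unit (2,3-cis); C4 is set relative to C3 by suprafacial transfer of the E geometry of 9 (3,4-trans), and in a stepwise closure the same result is favoured by allylic strain in the C4 cation, which puts C4a anti to the C3–O bond. The step needs regioselectivity (secured by the catechin ring, which stabilises charge only at C4, and by the two equivalent ortho positions of the symmetric ring A), endo over exo selectivity (argued from the peri 5-benzyloxy group and the two ortho substituents of the catechin ring, which should keep that ring out of the endo position) and reagent-controlled face selectivity over the remote stereocentres of the catechin unit; low temperature, molecular sieves and a catalytic amount of acid protect the enol ester and the new interflavan bond.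

Step 10
Reactants: 16 tridecabenzyl ether of the target
Product: 17 epigallocatechin 3-O-gallate-(4β→8)-catechin (CNP0129434.1)
Conditions: H2 (1 atm), Pd(OH)2/C, THF/MeOH/H2O, rt; filtration, lyophilisation
Reagents that add atoms: none
Why: neutral hydrogenolysis should cleave all thirteen benzyl ethers while the secondary gallate ester, the interflavan C4–C8 bond and all five stereocentres are inert to these conditions.

**Compound list**

1 | (+)-catechin, (2R,3S)-2-(3,4-dihydroxyphenyl)chromane-3,5,7-triol | c1c(O)cc(O)c2c1O[C@H](c1ccc(O)c(O)c1)[C@@H](O)C2 | starting material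
2 | 5,7,3',4'-tetra-O-benzyl-(+)-catechin | c1c(OCc3ccccc3)cc(OCc3ccccc3)c2c1O[C@H](c1ccc(OCc3ccccc3)c(OCc3ccccc3)c1)[C@@H](O)C2 | intermediate
3 | 3,5,7,3',4'-penta-O-benzyl-(+)-catechin | c1c(OCc3ccccc3)cc(OCc3ccccc3)c2c1O[C@H](c1ccc(OCc3ccccc3)c(OCc3ccccc3)c1)[C@@H](OCc3ccccc3)C2 | intermediate
4 | 8-bromo-3,5,7,3',4'-penta-O-benzyl-(+)-catechin | Brc1c(OCc3ccccc3)cc(OCc3ccccc3)c2c1O[C@H](c1ccc(OCc3ccccc3)c(OCc3ccccc3)c1)[C@@H](OCc3ccccc3)C2 | intermediate
5 | (E)-1,2-bis(4,4,5,5-tetramethyl-1,3,2-dioxaborolan-2-yl)ethene | CC1(C)OB(/C=C/B2OC(C)(C)C(C)(C)O2)OC1(C)C | starting material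
6 | (E)-2-(penta-O-benzylcatechin-8-yl)ethenylboronic acid pinacol ester | CC1(C)OB(/C=C/c2c(OCc3ccccc3)cc(OCc3ccccc3)c4c2O[C@H](c2ccc(OCc3ccccc3)c(OCc3ccccc3)c2)[C@@H](OCc3ccccc3)C4)OC1(C)C | intermediate
7 | potassium (E)-[2-(penta-O-benzylcatechin-8-yl)ethenyl]trifluoroborate | [K+].F[B-](F)(F)/C=C/c1c(OCc3ccccc3)cc(OCc3ccccc3)c2c1O[C@H](c1ccc(OCc3ccccc3)c(OCc3ccccc3)c1)[C@@H](OCc3ccccc3)C2 | intermediate
8 | 3,4,5-tris(benzyloxy)benzoic acid | OC(=O)c1cc(OCc2ccccc2)c(OCc2ccccc2)c(OCc2ccccc2)c1 | starting material
9 | (E)-2-(penta-O-benzylcatechin-8-yl)ethenyl 3,4,5-tris(benzyloxy)benzoate | O=C(O/C=C/c1c(OCc3ccccc3)cc(OCc3ccccc3)c2c1O[C@H](c1ccc(OCc3ccccc3)c(OCc3ccccc3)c1)[C@@H](OCc3ccccc3)C2)c1cc(OCc3ccccc3)c(OCc3ccccc3)c(OCc3ccccc3)c1 | intermediate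
10 | 3,4,5-tris(benzyloxy)benzaldehyde | O=Cc1cc(OCc2ccccc2)c(OCc2ccccc2)c(OCc2ccccc2)c1 | starting material
11 | 3,4,5-tris(benzyloxy)benzaldehyde dimethyl acetal | COC(OC)c1cc(OCc2ccccc2)c(OCc2ccccc2)c(OCc2ccccc2)c1 | intermediate
12 | 3,5-bis(benzyloxy)phenol | Oc1cc(OCc2ccccc2)cc(OCc2ccccc2)c1 | starting material
13 | racemic α-chloro-3,4,5-tris(benzyloxy)benzyl methyl ether | COC(Cl)c1cc(OCc2ccccc2)c(OCc2ccccc2)c(OCc2ccccc2)c1 | intermediate
14 | racemic [3,5-bis(benzyloxy)phenoxy](methoxy)[3,4,5-tris(benzyloxy)phenyl]methane | COC(Oc1cc(OCc2ccccc2)cc(OCc2ccccc2)c1)c1cc(OCc2ccccc2)c(OCc2ccccc2)c(OCc2ccccc2)c1 | intermediate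
15 | (E)-O-[3,5-bis(benzyloxy)phenyl] oxocarbenium ion of 10 (cation; counter-ion the chiral phosphoramidate) | O(Cc1ccccc1)c1cc(OCc2ccccc2)cc(/[O+]=C/c2cc(OCc3ccccc3)c(OCc3ccccc3)c(OCc3ccccc3)c2)c1 | intermediate
16 | 5,7,3',4',5'-penta-O-benzyl-epigallocatechin 3-O-[3,4,5-tris(benzyloxy)benzoate]-(4β→8)-3,5,7,3',4'-penta-O-benzylcatechin | O=C(O[C@@H]1[C@@H](c2c(OCc4ccccc4)cc(OCc4ccccc4)c3c2O[C@H](c2ccc(OCc4ccccc4)c(OCc4ccccc4)c2)[C@@H](OCc4ccccc4)C3)c2c(OCc4ccccc4)cc(OCc4ccccc4)cc2O[C@@H]1c1cc(OCc4ccccc4)c(OCc4ccccc4)c(OCc4ccccc4)c1)c1cc(OCc4ccccc4)c(OCc4ccccc4)c(OCc4ccccc4)c1 | intermediate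
17 | epigallocatechin 3-O-gallate-(4β→8)-catechin (CNP0129434.1) | O=C(O[C@@H]1[C@@H](c2c(O)cc(O)c3c2O[C@H](c2ccc(O)c(O)c2)[C@@H](O)C3)c2c(O)cc(O)cc2O[C@@H]1c1cc(O)c(O)c(O)c1)c1cc(O)c(O)c(O)c1 | target

**Summary**

Total step count: 10. Longest linear sequence: 8 steps (steps 1 to 6, 9 and 10, from (+)-catechin).

Steps most likely to fail:

1. Step 9 (proposed new method). Possible failures are poor endo/exo or enantioface selectivity, Friedel–Crafts attack of the oxocarbenium ion at the free C6 of the catechin ring, ionisation of the acetal in the opposite sense followed by C-benzylation of ring A, and acid-induced oligomerisation of the electron-rich enol ester. Fallback, known chemistry: the interflavan bond is made by Lewis-acid-mediated condensation of a C4-activated electrophile with a flavan nucleophile. It sets out from 3 and 8 and returns at 16. Purchased (−)-epigallocatechin F1 is benzylated on its five phenols (BnBr, K2CO3, DMF) to 5,7,3',4',5'-penta-O-benzyl-(−)-epigallocatechin F2. F2 is oxidised at C4 with DDQ in the presence of 2-ethoxyethanol (CH2Cl2, rt) to the 4β-(2-ethoxyethoxy) ether F3. F3 is esterified at O3 with acid 8 (EDC·HCl, DMAP, CH2Cl2) to the gallate F4. F4 is then condensed with an excess of nucleophile 3 under TMSOTf (CH2Cl2, −78 °C); the 3-acyloxy group should direct C8 of 3 to the 4β face, giving 16.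

2. Step 6. Protodeboronation or oxidative degradation of the very electron-rich alkenyltrifluoroborate under copper and oxygen may outpace C–O coupling. Fallback: enol ester formation by O-acylation of an aldehyde, setting out from 6 and 8 and returning at 9. Boronate 6 is oxidised (NaBO3·4H2O, THF/H2O) to (penta-O-benzylcatechin-8-yl)acetaldehyde F5. Acid 8 is converted with oxalyl chloride and catalytic DMF into 3,4,5-tris(benzyloxy)benzoyl chloride F6. Acylation of the enolate of F5 with F6 (Et3N, DMAP, CH2Cl2) should give 9 together with its Z isomer F7. F7 is equilibrated to the less hindered 9 by thiyl-radical addition–elimination (PhSSPh, visible light) before chromatography.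

3. Step 4. Oxidative addition at the hindered, electron-rich bromide may be slow, and double coupling or protodeboronation of the product may compete. Fallback: olefination instead of cross-coupling, setting out from 4 and returning at 6. Bromine–lithium exchange (n-BuLi, THF, −78 °C) and trapping with DMF give 8-formyl-penta-O-benzylcatechin F8. Boron–Wittig olefination of F8 with lithiated bis(pinacolboryl)methane (CH2(Bpin)2, LiTMP, THF, −78 °C to rt) should give 6 with E selectivity.

Further compounds

F1 | step 9 | (−)-epigallocatechin (purchased) | O[C@@H]1Cc2c(O)cc(O)cc2O[C@@H]1c1cc(O)c(O)c(O)c1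
F2 | step 9 | 5,7,3',4',5'-penta-O-benzyl-(−)-epigallocatechin | O[C@@H]1Cc2c(OCc3ccccc3)cc(OCc3ccccc3)cc2O[C@@H]1c1cc(OCc3ccccc3)c(OCc3ccccc3)c(OCc3ccccc3)c1
F3 | step 9 | 4β-(2-ethoxyethoxy)-5,7,3',4',5'-penta-O-benzyl-epigallocatechin | O[C@@H]1[C@@H](OCCOCC)c2c(OCc3ccccc3)cc(OCc3ccccc3)cc2O[C@@H]1c1cc(OCc3ccccc3)c(OCc3ccccc3)c(OCc3ccccc3)c1
F4 | step 9 | 4β-(2-ethoxyethoxy)-5,7,3',4',5'-penta-O-benzyl-epigallocatechin 3-O-[3,4,5-tris(benzyloxy)benzoate] | O=C(O[C@@H]1[C@@H](OCCOCC)c2c(OCc3ccccc3)cc(OCc3ccccc3)cc2O[C@@H]1c1cc(OCc3ccccc3)c(OCc3ccccc3)c(OCc3ccccc3)c1)c1cc(OCc3ccccc3)c(OCc3ccccc3)c(OCc3ccccc3)c1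
F5 | step 6 | (penta-O-benzylcatechin-8-yl)acetaldehyde | O=CCc1c(OCc3ccccc3)cc(OCc3ccccc3)c2c1O[C@H](c1ccc(OCc3ccccc3)c(OCc3ccccc3)c1)[C@@H](OCc3ccccc3)C2
F6 | step 6 | 3,4,5-tris(benzyloxy)benzoyl chloride | O=C(Cl)c1cc(OCc2ccccc2)c(OCc2ccccc2)c(OCc2ccccc2)c1
F7 | step 6 | (Z)-2-(penta-O-benzylcatechin-8-yl)ethenyl 3,4,5-tris(benzyloxy)benzoate | O=C(O/C=C\c1c(OCc3ccccc3)cc(OCc3ccccc3)c2c1O[C@H](c1ccc(OCc3ccccc3)c(OCc3ccccc3)c1)[C@@H](OCc3ccccc3)C2)c1cc(OCc3ccccc3)c(OCc3ccccc3)c(OCc3ccccc3)c1
F8 | step 4 | 8-formyl-3,5,7,3',4'-penta-O-benzyl-(+)-catechin | O=Cc1c(OCc3ccccc3)cc(OCc3ccccc3)c2c1O[C@H](c1ccc(OCc3ccccc3)c(OCc3ccccc3)c1)[C@@H](OCc3ccccc3)C2
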